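**Plan**

- Retrosynthesis: after removal of the three phenol protecting groups, the aryl ketone bond C4–C4a of ring C is cut first, then the ether bond O1–C2, then the two aryl–prenyl bonds. This leads back to phloroglucinol, prenyl bromide and a 4-hydroxybenzoylacetate.
- Forward: ring A is bought and C-prenylated twice, and ring B arrives with the keto ester. The two halves are joined through O1–C2, and ring C, the only ring that is made, closes last through C4–C4a.
- Enabling feature: 2,4-diprenylphloroglucinol has a mirror plane through its central hydroxyl (later 7-OH) and its single unsubstituted ring carbon (later C4a). The two hydroxyls next to that carbon (later O1 and 5-OH) are equivalent, so etherifying either one leaves exactly one position of ring A at which the tethered acyl group can close ring C.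
- Stereochemistry: C2 is the only stereocentre. Catalyst-controlled transfer hydrogenation gives the (R)-carbinol and Mitsunobu etherification inverts it to (S); every later step is chosen to leave the C2–O1 bond untouched.

Key step: step 8

Assumption: the aryl acetate is taken to survive acetic acid-buffered fluoride, so the silyl and acetyl groups are removed in two separate mild steps; partial early loss of the acetate would simply converge on the target.

**Route**

Step 1
Reactants: 1 phloroglucinol; 2 prenyl bromide (2 equiv)
Product: 3 2,4-bis(3-methylbut-2-enyl)benzene-1,3,5-triol (2,4-diprenylphloroglucinol)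
Conditions: KOH, H2O, 0 °C to rt, argon
Reagents that add atoms: none
Why: Phenoxide C-alkylation (nuclear prenylation) in water, where hydrogen bonding to the phenoxide oxygens steers the ambident anion to carbon; the three ring carbons of 1 are equivalent and so are the two left after the first alkylation, so 3 is the only nuclear dialkylation product and is separated from mono- and over-alkylated material by chromatography.

Step 2
Reactants: 4 ethyl 3-(4-hydroxyphenyl)-3-oxopropanoate
Product: 5 allyl 3-(4-hydroxyphenyl)-3-oxopropanoate
Conditions: allyl alcohol (5 equiv), DMAP (cat.), toluene, reflux, 4 Å molecular sieves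
Reagents that add atoms: allyl alcohol, C=CCO
Why: DMAP-catalysed transesterification of a β-keto ester, which runs through the enol/acylketene manifold of β-keto esters and is driven by trapping of ethanol on the sieves; the phenol is a far poorer nucleophile than the excess allyl alcohol, and the allyl ester is installed so that the acid can later be freed without base.

Step 3
Reactants: 5 allyl 3-(4-hydroxyphenyl)-3-oxopropanoate
Product: 6 allyl 3-(4-acetoxyphenyl)-3-oxopropanoate
Conditions: Ac2O (1.05 equiv), pyridine, CH2Cl2, 0 °C
Reagents that add atoms: acetic anhydride, CC(=O)OC(C)=O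
Why: Acetylation of the phenol, much faster than enol acetylation of the β-keto ester at 0 °C with one equivalent, turns the strongly donating 4-hydroxy group into a weakly donating acetoxy group that later suppresses benzylic ionisation.

Step 4
Reactants: 6 allyl 3-(4-acetoxyphenyl)-3-oxopropanoate
Product: 7 allyl (R)-3-(4-acetoxyphenyl)-3-hydroxypropanoate
Conditions: RuCl(p-cymene)[(R,R)-TsDPEN] (1 mol %), HCO2H/Et3N (5:2), CH2Cl2, 30 °C
Reagents that add atoms: none
Why: Noyori–Ikariya asymmetric transfer hydrogenation of an aryl β-keto ester: the (R,R)-catalyst, which gives (R)-1-arylethanols from aryl methyl ketones through its CH/π-controlled six-membered transition state, should deliver hydride to the Si face and set the (R)-carbinol, while the isolated allyl alkene and the aryl acetate are inert to the ruthenium hydride.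

Step 5
Reactants: 3 2,4-diprenylphloroglucinol (2.5 equiv); 7 allyl (R)-3-(4-acetoxyphenyl)-3-hydroxypropanoate
Product: 8 allyl (S)-3-(4-acetoxyphenyl)-3-[3,5-dihydroxy-2,4-bis(3-methylbut-2-enyl)phenoxy]propanoate
Conditions: PPh3, DIAD (betaine pre-formed), THF, 0 °C to rt
Reagents that add atoms: none
Why: Mitsunobu etherification: the phenoxide of 3 displaces the alkoxyphosphonium group of 7 in an SN2 step with inversion, turning the (R)-carbinol into the (S)-aryl ether; the two equivalent hydroxyls flanking the free ring carbon react in preference to the central one shielded by two prenyl groups, the excess of 3 suppresses double etherification, pre-forming the betaine keeps free azodicarboxylate away from the electron-rich ring, and the acetoxy-substituted benzylic carbon with its β-ester is a poor candidate for SN1 leakage.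

Step 6
Reactants: 8 allyl (S)-3-(4-acetoxyphenyl)-3-[3,5-dihydroxy-2,4-bis(3-methylbut-2-enyl)phenoxy]propanoate
Product: 9 allyl (S)-3-(4-acetoxyphenyl)-3-[3,5-bis(tert-butyldimethylsilyloxy)-2,4-bis(3-methylbut-2-enyl)phenoxy]propanoate
Conditions: TBSOTf, 2,6-lutidine, CH2Cl2, −40 to 0 °C
Reagents that add atoms: tert-butyldimethylsilyl triflate, CC(C)(C)[Si](C)(C)OS(=O)(=O)C(F)(F)F
Why: Silylation of both remaining phenols with the silyl triflate under non-nucleophilic buffering is strong enough for the hydroxyl between two prenyl groups and leaves the aryl acetate, the allyl ester and the β-aryloxy ester untouched, since no base able to trigger E1cB loss of the phenoxide is present.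

Step 7
Reactants: 9 allyl (S)-3-(4-acetoxyphenyl)-3-[3,5-bis(tert-butyldimethylsilyloxy)-2,4-bis(3-methylbut-2-enyl)phenoxy]propanoate
Product: 10 (S)-3-(4-acetoxyphenyl)-3-[3,5-bis(tert-butyldimethylsilyloxy)-2,4-bis(3-methylbut-2-enyl)phenoxy]propanoic acid
Conditions: Pd(PPh3)4 (5 mol %), N-methylaniline, THF, rt; pH 4 buffer work-up
Reagents that add atoms: none
Why: Tsuji–Trost deallylation: zerovalent palladium ionises only the allyl ester to a π-allyl complex that is captured by the weakly nucleophilic N-methylaniline, so the acid is released under neutral conditions without β-elimination of the phenol, aminolysis of the acetate or silyl loss, and the prenyl groups, which carry no allylic leaving group, are not engaged.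

Step 8
Reactants: 10 (S)-3-(4-acetoxyphenyl)-3-[3,5-bis(tert-butyldimethylsilyloxy)-2,4-bis(3-methylbut-2-enyl)phenoxy]propanoic acid
Product: 12 (2S)-2-(4-acetoxyphenyl)-5,7-bis(tert-butyldimethylsilyloxy)-6,8-bis(3-methylbut-2-enyl)chroman-4-one, via acid chloride 11 (not isolated)
Conditions: 1-chloro-N,N,2-trimethylprop-1-en-1-amine, CH2Cl2, 0 °C; then SnCl4, 2,6-di-tert-butyl-4-methylpyridine, CH2Cl2, −78 °C
Reagents that add atoms: none
Why: Intramolecular Friedel–Crafts acylation: the chloroenamine converts acid 10 into acid chloride 11 without releasing HCl, SnCl4 ionises 11 to an acylium ion (or its tight ion pair), the one unsubstituted carbon of ring A, activated by the ortho ether oxygen and by the ortho and para silyloxy groups, attacks it, and the hindered pyridine removes the proton of the Wheland intermediate, so that the C4–C4a bond is formed. The closest known reaction type is the acid chloride/Lewis acid cyclisation of 3-aryloxypropanoic acids to chroman-4-ones. Ring C closes in a 6-exo mode, the arene carbon adding to the acylium carbon whose C–O multiple bond stays outside the new six-membered ring. No stereocentre is created and the C2 centre from step 5 is only a spectator. Site selectivity is dictated by the substrate, since every other carbon of ring A is substituted; the selectivity that has to be secured is retention at C2 and survival of the prenyl alkenes, and it rests on the acetoxy-deactivated benzylic position (ionisation of C2–O1 disfavoured), the HCl-free activation, the proton scavenger and the low temperature.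

Step 9
Reactants: 12 (2S)-2-(4-acetoxyphenyl)-5,7-bis(tert-butyldimethylsilyloxy)-6,8-bis(3-methylbut-2-enyl)chroman-4-one
Product: 13 (2S)-2-(4-acetoxyphenyl)-5,7-dihydroxy-6,8-bis(3-methylbut-2-enyl)chroman-4-one (4'-O-acetyl-6,8-diprenylnaringenin)
Conditions: TBAF, AcOH (1:1), THF, 0 °C
Reagents that add atoms: none
Why: Fluoride-induced cleavage of the two aryl silyl ethers, both activated as ethers of an ortho/para-acylphenol, is buffered with acetic acid so that the phenoxides are protonated at once and base-induced retro-oxa-Michael opening to the chalcone, which would racemise C2, is avoided.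

Step 10
Reactants: 13 (2S)-2-(4-acetoxyphenyl)-5,7-dihydroxy-6,8-bis(3-methylbut-2-enyl)chroman-4-one
Product: 14 (2S)-6,8-diprenylnaringenin, (2S)-5,7-dihydroxy-2-(4-hydroxyphenyl)-6,8-bis(3-methylbut-2-enyl)chroman-4-one
Conditions: NH4OAc, MeOH/H2O (4:1), rt
Reagents that add atoms: none
Why: Ammonium acetate-mediated methanolysis of the aryl acetate, a neutral transesterification selective for phenolic acetates, frees the 4'-hydroxyl without acid that could cyclise the prenyl groups onto the neighbouring phenols and without base that could open ring C.

**Compound list**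

1 | phloroglucinol | Oc1cc(O)cc(O)c1 | starting material
2 | prenyl bromide | CC(C)=CCBr | starting material
3 | 2,4-bis(3-methylbut-2-enyl)benzene-1,3,5-triol | CC(C)=CCc1c(O)cc(O)c(CC=C(C)C)c1O | intermediate
4 | ethyl 3-(4-hydroxyphenyl)-3-oxopropanoate | CCOC(=O)CC(=O)c1ccc(O)cc1 | starting material
5 | allyl 3-(4-hydroxyphenyl)-3-oxopropanoate | C=CCOC(=O)CC(=O)c1ccc(O)cc1 | intermediate
6 | allyl 3-(4-acetoxyphenyl)-3-oxopropanoate | C=CCOC(=O)CC(=O)c1ccc(OC(C)=O)cc1 | intermediate
7 | allyl (R)-3-(4-acetoxyphenyl)-3-hydroxypropanoate | C=CCOC(=O)C[C@@H](O)c1ccc(OC(C)=O)cc1 | intermediate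
8 | allyl (S)-3-(4-acetoxyphenyl)-3-[3,5-dihydroxy-2,4-bis(3-methylbut-2-enyl)phenoxy]propanoate | C=CCOC(=O)C[C@@H](c1ccc(OC(C)=O)cc1)Oc1cc(O)c(CC=C(C)C)c(O)c1CC=C(C)C | intermediate
9 | allyl (S)-3-(4-acetoxyphenyl)-3-[3,5-bis(tert-butyldimethylsilyloxy)-2,4-bis(3-methylbut-2-enyl)phenoxy]propanoate | C=CCOC(=O)C[C@@H](c1ccc(OC(C)=O)cc1)Oc1cc(O[Si](C)(C)C(C)(C)C)c(CC=C(C)C)c(O[Si](C)(C)C(C)(C)C)c1CC=C(C)C | intermediate
10 | (S)-3-(4-acetoxyphenyl)-3-[3,5-bis(tert-butyldimethylsilyloxy)-2,4-bis(3-methylbut-2-enyl)phenoxy]propanoic acid | OC(=O)C[C@@H](c1ccc(OC(C)=O)cc1)Oc1cc(O[Si](C)(C)C(C)(C)C)c(CC=C(C)C)c(O[Si](C)(C)C(C)(C)C)c1CC=C(C)C | intermediate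
11 | (S)-3-(4-acetoxyphenyl)-3-[3,5-bis(tert-butyldimethylsilyloxy)-2,4-bis(3-methylbut-2-enyl)phenoxy]propanoyl chloride | ClC(=O)C[C@@H](c1ccc(OC(C)=O)cc1)Oc1cc(O[Si](C)(C)C(C)(C)C)c(CC=C(C)C)c(O[Si](C)(C)C(C)(C)C)c1CC=C(C)C | intermediate (not isolated)
12 | (2S)-2-(4-acetoxyphenyl)-5,7-bis(tert-butyldimethylsilyloxy)-6,8-bis(3-methylbut-2-enyl)chroman-4-one | O=C1C[C@@H](c2ccc(OC(C)=O)cc2)Oc2c(CC=C(C)C)c(O[Si](C)(C)C(C)(C)C)c(CC=C(C)C)c(O[Si](C)(C)C(C)(C)C)c12 | intermediate
13 | (2S)-2-(4-acetoxyphenyl)-5,7-dihydroxy-6,8-bis(3-methylbut-2-enyl)chroman-4-one | O=C1C[C@@H](c2ccc(OC(C)=O)cc2)Oc2c(CC=C(C)C)c(O)c(CC=C(C)C)c(O)c12 | intermediate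
14 | (2S)-6,8-diprenylnaringenin | CC(C)=CCc1c(O)c(CC=C(C)C)c2c(c1O)C(=O)C[C@@H](c1ccc(O)cc1)O2 | target

**Step count and risks**

Total step count: 10. Longest linear sequence: 9 steps (steps 2 to 10, from 4); step 1 supplies the second fragment for the union in step 5.

The three steps most likely to fail are steps 8, 5 and 1.

Step 8. The processes that may interfere are:
- Lewis-acid ionisation of the benzylic C2–O1 bond or β-elimination of the phenol, with loss of optical purity or of the side chain;
- addition of HCl to the prenyl alkenes;
- slow acylation if the twisted silyloxy groups donate poorly.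

The fallback reverses the polarity of the same C4–C4a bond formation and needs no acid. It sets out from allyl ester 9, whose only free ring carbon is iodinated with N-iodosuccinimide in MeCN at 0 °C to give the aryl iodide allyl (S)-3-(4-acetoxyphenyl)-3-[3,5-bis(tert-butyldimethylsilyloxy)-2-iodo-4,6-bis(3-methylbut-2-enyl)phenoxy]propanoate F1. Iodine–magnesium exchange with iPrMgCl·LiCl in THF at −40 °C, a temperature at which esters tolerate the exchange reagent, then generates the arylmagnesium. This should add to the allyl ester in a Parham-type cyclisation and expel allyloxide, coming back to the route at 12.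

Step 5. The processes that may interfere are:
- double etherification of the triol;
- reaction at the central hydroxyl;
- electrophilic amination of the free ring carbon by the azodicarboxylate;
- dehydration of the β-hydroxy ester to the cinnamate;
- partial SN1 leakage that erodes the enantiomeric purity.

The fallback removes the chemoselectivity question by differentiating the phenols before the coupling. It sets out from 3, which is persilylated with TBSCl and imidazole in DMF to 1,3,5-tris(tert-butyldimethylsilyloxy)-2,4-bis(3-methylbut-2-enyl)benzene F2. Catalytic Cs2CO3 in DMF/H2O at rt, stopped at partial conversion, should cleave one of the two equivalent, less shielded silyl ethers (the central one sits between two prenyl groups) to give 3,5-bis(tert-butyldimethylsilyloxy)-2,4-bis(3-methylbut-2-enyl)phenol F3. Mitsunobu coupling of this single free phenol with 7 (PPh3, DIAD, THF) then comes back to the route at 9, bypassing 8.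

Step 1. The processes that may interfere are statistical under- and over-alkylation, O-prenylation and geminal dialkylation with dearomatisation. The fallback blocks one ring carbon with a removable ester. It sets out from 2 and the purchased ester methyl 2,4,6-trihydroxybenzoate F4, whose two free ring carbons are equivalent and whose acylphloroglucinol character favours clean C-alkylation. Prenylation with 2 in aqueous KOH gives methyl 2,4,6-trihydroxy-3,5-bis(3-methylbut-2-enyl)benzoate F5. Hot aqueous methanolic KOH saponifies it to 2,4,6-trihydroxy-3,5-bis(3-methylbut-2-enyl)benzoic acid F6, which should decarboxylate in the same pot, and careful neutralisation comes back to the route at 3.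

**Further compounds**

F1 | step 8 | allyl (S)-3-(4-acetoxyphenyl)-3-[3,5-bis(tert-butyldimethylsilyloxy)-2-iodo-4,6-bis(3-methylbut-2-enyl)phenoxy]propanoate | C=CCOC(=O)C[C@@H](c1ccc(OC(C)=O)cc1)Oc1c(I)c(O[Si](C)(C)C(C)(C)C)c(CC=C(C)C)c(O[Si](C)(C)C(C)(C)C)c1CC=C(C)C
F2 | step 5 | 1,3,5-tris(tert-butyldimethylsilyloxy)-2,4-bis(3-methylbut-2-enyl)benzene | CC(C)=CCc1c(O[Si](C)(C)C(C)(C)C)cc(O[Si](C)(C)C(C)(C)C)c(CC=C(C)C)c1O[Si](C)(C)C(C)(C)C
F3 | step 5 | 3,5-bis(tert-butyldimethylsilyloxy)-2,4-bis(3-methylbut-2-enyl)phenol | CC(C)=CCc1c(O)cc(O[Si](C)(C)C(C)(C)C)c(CC=C(C)C)c1O[Si](C)(C)C(C)(C)C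
F4 | step 1 | methyl 2,4,6-trihydroxybenzoate (purchased) | COC(=O)c1c(O)cc(O)cc1O
F5 | step 1 | methyl 2,4,6-trihydroxy-3,5-bis(3-methylbut-2-enyl)benzoate | COC(=O)c1c(O)c(CC=C(C)C)c(O)c(CC=C(C)C)c1O
F6 | step 1 | 2,4,6-trihydroxy-3,5-bis(3-methylbut-2-enyl)benzoic acid | OC(=O)c1c(O)c(CC=C(C)C)c(O)c(CC=C(C)C)c1O
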